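## Retrosynthetic overview
1. Ring B is opened at its lactone C–O bond (tertiary OH on the spiro carbon plus a tartrate-derived CO2H). Ring A is opened at its lactone C–O bond (secondary OH plus a methyl ester).
2. Key disconnection: the bond between the spiro carbon and the neighbouring C(OH)(CO2H) carbon. It is made by aldol addition of the lithium enolate of di-tert-butyl L-tartrate acetonide to the ketone of a 4-silyloxy-2-oxo ester.
3. L-Tartrate supplies the CH(OH) centre directly and controls the two new fully substituted centres.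
4. The keto ester comes from 1,3-dithiane as a carbonyl linchpin, joined to an (R)-epoxide on one side and methyl chloroformate on the other. The epoxide comes from undec-10-enal by methylenation and hydrolytic kinetic resolution.
5. Ring order: ring A closes first, on desilylation. Ring B closes last, after the tert-butyl esters and the ketal are removed.

Assumption: the SMILES is read as (3R,4R,5S,8R)-8-(dec-9-en-1-yl)-3,4-dihydroxy-2,6-dioxo-1,7-dioxaspiro[4.4]nonane-4-carboxylic acid. Ring A is the lactone bearing the decenyl chain, and ring B is the lactone bearing the two hydroxyls and the acid.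

## Route

Step 1
Reactants: 1 undec-10-enal
Product: 2 rac-2-(dec-9-en-1-yl)oxirane
Conditions: Me3S+ I− (1.3 equiv), NaH (1.3 equiv), DMSO/THF, 0 °C to rt
Reagents that add atoms: trimethylsulfonium iodide, C[S+](C)C.[I-]
Why: Corey–Chaykovsky epoxidation, in which the sulfonium ylide adds to the aldehyde and the betaine closes to the terminal epoxide; the isolated alkene is inert to this nucleophilic reagent, and no stereocontrol is needed because the next step resolves.

Step 2
Reactants: 2 rac-2-(dec-9-en-1-yl)oxirane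
Product: 3 (2R)-2-(dec-9-en-1-yl)oxirane
Conditions: (R,R)-(salen)Co(OAc) (0.5 mol %; salen = N,N'-bis(3,5-di-tert-butylsalicylidene)cyclohexane-1,2-diaminate), H2O (0.55 equiv), minimal THF, 0 °C to rt, 18 h; chromatography
Reagents that add atoms: none
Why: Hydrolytic kinetic resolution, in which the (R,R)-cobalt salen complex hydrolyses the (S)-epoxide much faster than the (R)-epoxide, so the unreacted (R)-epoxide (future C8 of the target) is recovered in high ee at about 55% conversion.

Step 3
Reactants: 4 1,3-dithiane; 3 (2R)-2-(dec-9-en-1-yl)oxirane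
Product: 6 (2R)-1-(1,3-dithian-2-yl)dodec-11-en-2-ol, via 2-lithio-1,3-dithiane 5 (not isolated)
Conditions: n-BuLi (1.05 equiv), THF, −30 °C, 1.5 h; then 3, −30 to 0 °C; H2O quench
Reagents that add atoms: none
Why: Corey–Seebach dithiane umpolung with SN2 opening at the unsubstituted epoxide carbon, so the C–O stereocentre is not touched.

Step 4
Reactants: 6 (2R)-1-(1,3-dithian-2-yl)dodec-11-en-2-ol
Product: 7 tert-butyl{[(2R)-1-(1,3-dithian-2-yl)dodec-11-en-2-yl]oxy}dimethylsilane
Conditions: TBSCl (1.2 equiv), imidazole (2.5 equiv), DMF, rt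
Reagents that add atoms: tert-butyldimethylsilyl chloride, CC(C)(C)[Si](C)(C)Cl
Why: Standard silylation of a secondary alcohol, giving an ether that survives organolithium and enolate chemistry and is later removed by fluoride without touching the alkene.

Step 5
Reactants: 7 tert-butyl{[(2R)-1-(1,3-dithian-2-yl)dodec-11-en-2-yl]oxy}dimethylsilane
Product: 9 methyl 2-[(2R)-2-[(tert-butyldimethylsilyl)oxy]dodec-11-en-1-yl]-1,3-dithiane-2-carboxylate, via 2-lithiated dithiane 8 (not isolated)
Conditions: t-BuLi (1.1 equiv), THF/HMPA 10:1, −78 °C, 20 min; ClCO2Me (2 equiv), −78 °C; H2O quench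
Reagents that add atoms: methyl chloroformate, COC(=O)Cl
Why: Second dithiane metalation followed by C-acylation, in which HMPA keeps the silyl group on oxygen (no retro-Brook shift), the product has no acidic C–H left, and the terminal alkene is inert at −78 °C.

Step 6
Reactants: 9 methyl 2-[(2R)-2-[(tert-butyldimethylsilyl)oxy]dodec-11-en-1-yl]-1,3-dithiane-2-carboxylate
Product: 10 methyl (4R)-4-[(tert-butyldimethylsilyl)oxy]-2-oxotetradec-13-enoate
Conditions: PhI(OCOCF3)2 (1.5 equiv), MeCN/H2O 9:1, 0 °C, 20 min; dried by toluene azeotrope before use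
Reagents that add atoms: water, O
Why: Oxidative dethioacetalisation with a hypervalent iodine reagent, in which sulfur is oxidised far faster than a monosubstituted alkene and the short, cold, dilute-acid exposure spares the secondary TBS ether.

Step 7
Reactants: 11 di-tert-butyl (2R,3R)-tartrate (di-tert-butyl L-tartrate)
Product: 12 di-tert-butyl (4R,5R)-2,2-dimethyl-1,3-dioxolane-4,5-dicarboxylate
Conditions: 2-methoxypropene (3 equiv), camphorsulfonic acid (5 mol %), CH2Cl2, 0 °C to rt
Reagents that add atoms: 2-methoxypropene, C=C(C)OC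
Why: Acid-catalysed ketalisation with an enol ether, mild enough to leave the tert-butyl esters intact, with both stereocentres untouched.

Step 8
Reactants: 12 di-tert-butyl (4R,5R)-2,2-dimethyl-1,3-dioxolane-4,5-dicarboxylate; 10 methyl (4R)-4-[(tert-butyldimethylsilyl)oxy]-2-oxotetradec-13-enoate
Product: 14 di-tert-butyl (4R,5R)-4-[(2S,4R)-4-[(tert-butyldimethylsilyl)oxy]-2-hydroxy-1-methoxy-1-oxotetradec-13-en-2-yl]-2,2-dimethyl-1,3-dioxolane-4,5-dicarboxylate, via lithium ester enolate 13 (not isolated)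
Conditions: LiN(iPr)2 (1.1 equiv), THF, −78 °C, 30 min; 10 (0.85 equiv) in THF, −78 °C, 2 h; AcOH quench at −78 °C; chromatography
Reagents that add atoms: none
Why: Intermolecular lithium-enolate aldol addition to the ketone of an α-keto ester, in which the keto ester reaches the flat dioxolane enolate from the face anti to the neighbouring C5 tert-butyl ester (new ring centre R, the two ring esters now cis), and in the chair Zimmerman–Traxler array of the O-chelated enolate the CO2Me group sits axial where its carbonyl also binds lithium and the alkyl chain sits equatorial, giving the (S)-tertiary carbinol, with the minor carbinol epimer removed on silica.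

Step 9
Reactants: 14 the aldol adduct of step 8
Product: 16 di-tert-butyl (4R,5R)-4-[(3S,5R)-5-(dec-9-en-1-yl)-3-hydroxy-2-oxooxolan-3-yl]-2,2-dimethyl-1,3-dioxolane-4,5-dicarboxylate, via free hydroxy methyl ester 15 (not isolated)
Conditions: HF·pyridine, pyridine, THF, 0 °C to rt; then PPTS (10 mol %), toluene, 50 °C
Reagents that add atoms: none
Why: Fluoride desilylation followed by acid-catalysed γ-lactonisation (ring A), in which the methyl ester is the only ester the freed alcohol can attack because the tert-butyl esters are inert, the non-basic medium avoids retro-aldol, and no stereocentre is touched.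

Step 10
Reactants: 16 the ring A lactone of step 9
Product: 17 (4R,5R)-4-[(3S,5R)-5-(dec-9-en-1-yl)-3-hydroxy-2-oxooxolan-3-yl]-2,2-dimethyl-1,3-dioxolane-4,5-dicarboxylic acid
Conditions: TFA/CH2Cl2 1:2, 0 °C to rt, 3 h; evaporate
Reagents that add atoms: none
Why: Acidolysis of the tert-butyl esters by loss of isobutene, in which diluted TFA for a few hours does not protonate a monosubstituted alkene and the carbonyl-flanked tertiary alcohol cannot ionise.

Step 11
Reactants: 17 the diacid acetonide of step 10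
Product: 19 (3R,4R,5S,8R)-8-(dec-9-en-1-yl)-3,4-dihydroxy-2,6-dioxo-1,7-dioxaspiro[4.4]nonane-4-carboxylic acid, via triol diacid 18 (not isolated)
Conditions: 2 M aq HCl/1,4-dioxane 1:1, 50 °C; evaporate, toluene azeotrope; reversed-phase chromatography
Reagents that add atoms: none
Why: Acid hydrolysis of the ketal followed by acid-catalysed γ-lactonisation (ring B) between the tertiary OH and the CH(OH)CO2H group, which is the only pairing that gives a bis-γ-lactone and is therefore the thermodynamic product, while aqueous HCl at this strength leaves the terminal alkene and all four stereocentres unchanged.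

## Compound list
1 | undec-10-enal | C=CCCCCCCCCC=O | starting material
2 | rac-2-(dec-9-en-1-yl)oxirane | C=CCCCCCCCCC1CO1 | intermediate
3 | (2R)-2-(dec-9-en-1-yl)oxirane | C=CCCCCCCCC[C@@H]1CO1 | intermediate
4 | 1,3-dithiane | C1CSCSC1 | starting material
5 | 2-lithio-1,3-dithiane (not isolated) | [Li]C1SCCCS1 | intermediate
6 | (2R)-1-(1,3-dithian-2-yl)dodec-11-en-2-ol | C=CCCCCCCCC[C@@H](O)CC1SCCCS1 | intermediate
7 | tert-butyl{[(2R)-1-(1,3-dithian-2-yl)dodec-11-en-2-yl]oxy}dimethylsilane | C=CCCCCCCCC[C@@H](O[Si](C)(C)C(C)(C)C)CC1SCCCS1 | intermediate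
8 | 2-lithio derivative of 7 (not isolated) | C=CCCCCCCCC[C@@H](O[Si](C)(C)C(C)(C)C)CC1([Li])SCCCS1 | intermediate
9 | methyl 2-[(2R)-2-[(tert-butyldimethylsilyl)oxy]dodec-11-en-1-yl]-1,3-dithiane-2-carboxylate | C=CCCCCCCCC[C@@H](O[Si](C)(C)C(C)(C)C)CC1(C(=O)OC)SCCCS1 | intermediate
10 | methyl (4R)-4-[(tert-butyldimethylsilyl)oxy]-2-oxotetradec-13-enoate | C=CCCCCCCCC[C@@H](O[Si](C)(C)C(C)(C)C)CC(=O)C(=O)OC | intermediate
11 | di-tert-butyl (2R,3R)-tartrate | CC(C)(C)OC(=O)[C@H](O)[C@@H](O)C(=O)OC(C)(C)C | starting material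
12 | di-tert-butyl (4R,5R)-2,2-dimethyl-1,3-dioxolane-4,5-dicarboxylate | CC1(C)O[C@H]([C@@H](O1)C(=O)OC(C)(C)C)C(=O)OC(C)(C)C | intermediate
13 | lithium enolate of 12, OLi cis to the ring oxygen (not isolated) | [Li+].[O-]/C(OC(C)(C)C)=C1\OC(C)(C)O[C@H]1C(=O)OC(C)(C)C | intermediate
14 | di-tert-butyl (4R,5R)-4-[(2S,4R)-4-[(tert-butyldimethylsilyl)oxy]-2-hydroxy-1-methoxy-1-oxotetradec-13-en-2-yl]-2,2-dimethyl-1,3-dioxolane-4,5-dicarboxylate | C=CCCCCCCCC[C@@H](O[Si](C)(C)C(C)(C)C)C[C@@]([C@]1(C(=O)OC(C)(C)C)OC(C)(C)O[C@H]1C(=O)OC(C)(C)C)(O)C(=O)OC | intermediate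
15 | di-tert-butyl (4R,5R)-4-[(2S,4R)-2,4-dihydroxy-1-methoxy-1-oxotetradec-13-en-2-yl]-2,2-dimethyl-1,3-dioxolane-4,5-dicarboxylate (not isolated) | C=CCCCCCCCC[C@@H](O)C[C@@]([C@]1(C(=O)OC(C)(C)C)OC(C)(C)O[C@H]1C(=O)OC(C)(C)C)(O)C(=O)OC | intermediate
16 | di-tert-butyl (4R,5R)-4-[(3S,5R)-5-(dec-9-en-1-yl)-3-hydroxy-2-oxooxolan-3-yl]-2,2-dimethyl-1,3-dioxolane-4,5-dicarboxylate | C=CCCCCCCCC[C@@H]1C[C@@]([C@]2(C(=O)OC(C)(C)C)OC(C)(C)O[C@H]2C(=O)OC(C)(C)C)(O)C(=O)O1 | intermediate
17 | (4R,5R)-4-[(3S,5R)-5-(dec-9-en-1-yl)-3-hydroxy-2-oxooxolan-3-yl]-2,2-dimethyl-1,3-dioxolane-4,5-dicarboxylic acid | C=CCCCCCCCC[C@@H]1C[C@@]([C@]2(C(=O)O)OC(C)(C)O[C@H]2C(=O)O)(O)C(=O)O1 | intermediate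
18 | (2R,3R)-2-[(3S,5R)-5-(dec-9-en-1-yl)-3-hydroxy-2-oxooxolan-3-yl]-2,3-dihydroxybutanedioic acid (not isolated) | C=CCCCCCCCC[C@@H]1C[C@@]([C@@](O)(C(=O)O)[C@@H](O)C(=O)O)(O)C(=O)O1 | intermediate
19 | (3R,4R,5S,8R)-8-(dec-9-en-1-yl)-3,4-dihydroxy-2,6-dioxo-1,7-dioxaspiro[4.4]nonane-4-carboxylic acid | C=CCCCCCCCC[C@@H]1C[C@@]2(OC(=O)[C@H](O)[C@]2(O)C(=O)O)C(=O)O1 | target

## Step count
Total step count: 11.
Longest linear sequence: 10 (steps 1–6 and 8–11). Step 7 is the one-step side branch.

## Three steps most likely to fail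

**Step 8.** The basic enolate 13 may deprotonate keto ester 10 instead of adding to it, or the ratio at the tertiary carbinol may be poor. The fallback builds the tertiary carbinol in two C–C bond formations instead of one. It sets out from 7 and 12 and comes back at 14.
- Dithiane 7 carries no ester and hydrolyses easily (MeI, CaCO3, aq MeCN, 45 °C) to the aldehyde (3R)-3-[(tert-butyldimethylsilyl)oxy]tridec-12-enal F1.
- Enolate 13, made from 12 as in step 8, adds to this more reactive and less acidic aldehyde, again anti to the C5 ester. This gives the secondary aldol di-tert-butyl (4S,5R)-4-[(3R)-3-[(tert-butyldimethylsilyl)oxy]-1-hydroxytridec-12-en-1-yl]-2,2-dimethyl-1,3-dioxolane-4,5-dicarboxylate F2. Both carbinol epimers are usable. The ring descriptor changes only through a priority switch.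
- Dess–Martin periodinane oxidises F2 to the ketone di-tert-butyl (4R,5R)-4-[(3R)-3-[(tert-butyldimethylsilyl)oxy]tridec-12-enoyl]-2,2-dimethyl-1,3-dioxolane-4,5-dicarboxylate F3.
- 1-Methoxyvinyllithium (from methyl vinyl ether and t-BuLi, with MgBr2·OEt2, THF, −78 °C) adds under Cram-chelate control through the ketone oxygen and the ring oxygen, on the side away from the dioxolane ring carbon. The product is the tertiary alcohol di-tert-butyl (4R,5R)-4-[(3R,5R)-5-[(tert-butyldimethylsilyl)oxy]-3-hydroxy-2-methoxypentadeca-1,14-dien-3-yl]-2,2-dimethyl-1,3-dioxolane-4,5-dicarboxylate F4.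
- Ozone, titrated at −78 °C in CH2Cl2/MeOH against Sudan Red 7B and then treated with Me2S, cleaves only the electron-rich enol ether. This turns C(OMe)=CH2 directly into CO2Me, which is 14.

**Step 6.** The ester-bearing dithiane may be slow to unmask, or the alkene or TBS ether may be attacked. The fallback removes sulfur from the plan and builds the keto ester by olefination. It sets out from 2 and comes back at 10.
- Resolution of 2 with the enantiomeric catalyst (S,S)-(salen)Co(OAc) and 0.45 equiv of H2O gives the diol (2R)-dodec-11-ene-1,2-diol F5.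
- TBSCl and imidazole give the bis-silyl ether (2R)-1,2-bis[(tert-butyldimethylsilyl)oxy]dodec-11-ene F6.
- HF·pyridine in THF/pyridine at 0 °C removes only the primary silyl group, giving the alcohol (2R)-2-[(tert-butyldimethylsilyl)oxy]dodec-11-en-1-ol F7.
- Dess–Martin oxidation gives the aldehyde (2R)-2-[(tert-butyldimethylsilyl)oxy]dodec-11-enal F8.
- Horner–Wadsworth–Emmons reaction with methyl 2-[(tert-butyldimethylsilyl)oxy]-2-(dimethoxyphosphoryl)acetate and LiN(SiMe3)2 at −78 °C gives the silyl enol ether methyl (4R)-2,4-bis[(tert-butyldimethylsilyl)oxy]tetradeca-2,13-dienoate F9 as an E/Z mixture.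
- Et3N·3HF at 0 °C cleaves the enol silane much faster than the alkyl silyl ether, and tautomerisation gives 10.

**Step 11.** The electron-poor acetonide may hydrolyse slowly, and forcing acid endangers the alkene. The fallback removes the ketal first, by irreversible exchange with a dithiol rather than by hydrolysis, and leaves ester acidolysis for last. It sets out from 16 and comes back at 18, which closes to 19.
- Propane-1,3-dithiol (1.5 equiv) and BF3·OEt2 (0.3 equiv) in CH2Cl2 at −20 to 0 °C transfer the isopropylidene group to sulfur. This gives the triol di-tert-butyl (2R,3R)-2-[(3S,5R)-5-(dec-9-en-1-yl)-3-hydroxy-2-oxooxolan-3-yl]-2,3-dihydroxybutanedioate F10.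
- TFA/CH2Cl2 1:2 then cleaves both tert-butyl esters to give 18. On evaporation and toluene azeotrope, 18 lactonises to 19.

## Further compounds
F1 | step 8 | (3R)-3-[(tert-butyldimethylsilyl)oxy]tridec-12-enal | C=CCCCCCCCC[C@@H](O[Si](C)(C)C(C)(C)C)CC=O
F2 | step 8 | di-tert-butyl (4S,5R)-4-[(3R)-3-[(tert-butyldimethylsilyl)oxy]-1-hydroxytridec-12-en-1-yl]-2,2-dimethyl-1,3-dioxolane-4,5-dicarboxylate (carbinol epimers) | C=CCCCCCCCC[C@@H](O[Si](C)(C)C(C)(C)C)CC(O)[C@]1(C(=O)OC(C)(C)C)OC(C)(C)O[C@H]1C(=O)OC(C)(C)C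
F3 | step 8 | di-tert-butyl (4R,5R)-4-[(3R)-3-[(tert-butyldimethylsilyl)oxy]tridec-12-enoyl]-2,2-dimethyl-1,3-dioxolane-4,5-dicarboxylate | C=CCCCCCCCC[C@@H](O[Si](C)(C)C(C)(C)C)CC(=O)[C@]1(C(=O)OC(C)(C)C)OC(C)(C)O[C@H]1C(=O)OC(C)(C)C
F4 | step 8 | di-tert-butyl (4R,5R)-4-[(3R,5R)-5-[(tert-butyldimethylsilyl)oxy]-3-hydroxy-2-methoxypentadeca-1,14-dien-3-yl]-2,2-dimethyl-1,3-dioxolane-4,5-dicarboxylate | C=CCCCCCCCC[C@@H](O[Si](C)(C)C(C)(C)C)C[C@@]([C@]1(C(=O)OC(C)(C)C)OC(C)(C)O[C@H]1C(=O)OC(C)(C)C)(O)C(=C)OC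
F5 | step 6 | (2R)-dodec-11-ene-1,2-diol | C=CCCCCCCCC[C@@H](O)CO
F6 | step 6 | (2R)-1,2-bis[(tert-butyldimethylsilyl)oxy]dodec-11-ene | C=CCCCCCCCC[C@@H](O[Si](C)(C)C(C)(C)C)CO[Si](C)(C)C(C)(C)C
F7 | step 6 | (2R)-2-[(tert-butyldimethylsilyl)oxy]dodec-11-en-1-ol | C=CCCCCCCCC[C@@H](O[Si](C)(C)C(C)(C)C)CO
F8 | step 6 | (2R)-2-[(tert-butyldimethylsilyl)oxy]dodec-11-enal | C=CCCCCCCCC[C@@H](O[Si](C)(C)C(C)(C)C)C=O
F9 | step 6 | methyl (4R)-2,4-bis[(tert-butyldimethylsilyl)oxy]tetradeca-2,13-dienoate (E/Z mixture) | C=CCCCCCCCC[C@@H](O[Si](C)(C)C(C)(C)C)C=C(O[Si](C)(C)C(C)(C)C)C(=O)OC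
F10 | step 11 | di-tert-butyl (2R,3R)-2-[(3S,5R)-5-(dec-9-en-1-yl)-3-hydroxy-2-oxooxolan-3-yl]-2,3-dihydroxybutanedioate | C=CCCCCCCCC[C@@H]1C[C@@]([C@@](O)(C(=O)OC(C)(C)C)[C@@H](O)C(=O)OC(C)(C)C)(O)C(=O)O1
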